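## Retrosynthetic overview

1. The C16 hydroperoxide and the C14=C15 alkene of ring C come from a Schenck ene reaction of the Δ15(16) olefin. Ring C itself (C14–C18, C22) and the C19 carbinol come from a terpineol-type cation–olefin cyclisation that forms C17–C18.
2. The C14–C22 bond, which joins the two halves and sets C14 and C22, comes from an Ireland–Claisen rearrangement of the ester of a C15 acid (rings A/B) with (R)-1,4,4-trimethylcyclohex-2-en-1-ol (ring D).
3. Rings A and B (oxepane O1/C2–C7 trans-fused to cyclohexane C6–C11), with C6, C7, C10, C11 and the tertiary C10–O bond, come from one Lewis-acid cascade of the bis-epoxide of farnesyl tert-butyl carbonate. The farnesol oxygen on C12 ends the cascade through its Boc carbonyl.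
4. Order of ring formation: A and B together (step 3), D brought in from 4,4-dimethylcyclohexanone (steps 9–11), C last (step 16).

Key step: step 3

Remark: atoms are numbered as in squalene (O1/C2–C7 = oxepane ring A, C6–C11 = ring B, C12–C13 = linker, C14–C18/C22 = ring C, C18–C23 = ring D); it is assumed that the L-fructose-derived Shi ketone delivers the (S)-configured epoxide CH centres needed in 3 and 13 (the D-fructose-derived ketone would be used for 13 if its sense proved opposite).

## Route

Step 1
Reactants: 1 (2E,6E)-farnesol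
Product: 2 tert-butyl (2E,6E)-farnesyl carbonate
Conditions: Boc2O, DMAP (cat.), MeCN, 0 °C to rt
Reagents that add atoms: di-tert-butyl dicarbonate, CC(C)(C)OC(=O)OC(=O)OC(C)(C)C
Why: DMAP-catalysed alkoxycarbonylation of the primary allylic alcohol installs the group that later deactivates the C10=C11 alkene towards epoxidation and terminates the cascade.

Step 2
Reactants: 2 tert-butyl (2E,6E)-farnesyl carbonate
Product: 3 (3S,6S,7S)-bis-epoxide of 2 (epoxides at C2–C3 and C6–C7, C10=C11 kept)
Conditions: L-fructose-derived Shi ketone (30 mol %), Oxone, K2CO3, Bu4NHSO4 (cat.), MeCN–DMM–aq. buffer pH 10.5, 0 °C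
Reagents that add atoms: Oxone (potassium peroxymonosulfate), [K+].[O-]S(=O)(=O)OO
Why: Shi asymmetric epoxidation through the spiro dioxirane transition state sets C3, C6 and C7 on the two electron-rich trisubstituted alkenes, while the allylic carbonate inductively protects the C10=C11 alkene.

Step 3
Reactants: 3 (3S,6S,7S)-bis-epoxide
Product: 4 tricyclic carbonate (rings A/B, cyclic carbonate across C10–O and C12–O, C3–OTMS)
Conditions: TMSOTf, 2,6-di-tert-butyl-4-methylpyridine, CH2Cl2, −78 °C
Reagents that add atoms: trimethylsilyl trifluoromethanesulfonate, C[Si](C)(C)OS(=O)(=O)C(F)(F)F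
Why: TMSOTf activates the terminal epoxide, the C6–C7 epoxide oxygen opens it at the tertiary C2 (7-endo) to close the oxepane as a bicyclic epoxonium ion, the C10=C11 alkene attacks C6 with inversion (6-endo, chair) to close ring B, and the C10 cation is captured by the Boc carbonyl oxygen (6-exo) with loss of isobutene. The closest known reaction types are the Lewis-acid tandem oxa-/carbacyclisation of 1,5-diepoxides ended by a π-nucleophile, the cyclisation of epoxyfarnesyl acetate with acetate participation, and tert-butyl carbonate termination of epoxide cascades. C3 and C7 keep their epoxide configurations and C6 is inverted by anti attack, which gives the trans A/B fusion. C11 (C12 equatorial) follows from the E alkene in a chair with the C6 methyl axial, and C10 (O equatorial, methyl axial) from anti addition of C6 and the carbonate oxygen across that alkene. The step needs endo opening at the tertiary epoxide carbons (secured by trisubstitution of both epoxides), alkene attack before elimination (the alkene sits six atoms from C6 and the hindered base suppresses protic pathways), and carbonate capture before proton loss (intramolecular, six-membered).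

Step 4
Reactants: 4 tricyclic carbonate
Product: 5 A/B triol (C3–OH, C10–OH, C12–OH)
Conditions: K2CO3 (cat.), MeOH, rt
Reagents that add atoms: none
Why: Base-catalysed methanolysis (transesterification) cleaves the cyclic carbonate and the TMS ether without touching a stereocentre.

Step 5
Reactants: 5 A/B triol
Product: 6 tris(triethylsilyl) ether of 5
Conditions: TESOTf, 2,6-lutidine, CH2Cl2, 0 °C
Reagents that add atoms: triethylsilyl trifluoromethanesulfonate, CC[Si](CC)(CC)OS(=O)(=O)C(F)(F)F
Why: Silyl triflate silylation covers the primary, the neopentyl secondary and the tertiary hydroxyl, so that the later basic steps cannot trigger a retro-aldol opening at C10–C11.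

Step 6
Reactants: 6 tris(triethylsilyl) ether
Product: 7 C12 aldehyde (C3,C10-bis-OTES)
Conditions: (COCl)2, DMSO, CH2Cl2, −78 to −40 °C; Et3N
Reagents that add atoms: none
Why: Swern conditions cleave and oxidise a primary TES ether directly while secondary and tertiary TES ethers survive; C11 keeps its equatorial, more stable configuration.

Step 7
Reactants: 7 C12 aldehyde
Product: 8 (12Z)-alkenoic acid (C12=C13, C15 carboxylic acid)
Conditions: (2-carboxyethyl)triphenylphosphonium bromide, NaHMDS (2 equiv), THF, −78 °C to rt; aq. HCl work-up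
Reagents that add atoms: (2-carboxyethyl)triphenylphosphonium bromide, OC(=O)CC[P+](c1ccccc1)(c1ccccc1)c1ccccc1.[Br-]
Why: Wittig olefination with the non-stabilised carboxylate ylide adds C13–C15 in one step and gives the Z alkene, whose geometry is irrelevant after step 8.

Step 8
Reactants: 8 (12Z)-alkenoic acid
Product: 9 saturated C15 acid (C11–CH2CH2CH2CO2H)
Conditions: H2 (1 atm), Pd/C, EtOAc, rt
Reagents that add atoms: none
Why: Heterogeneous hydrogenation reduces the only alkene and leaves the silyl ethers intact.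

Step 9
Reactants: 10 4,4-dimethylcyclohexanone
Product: 12 1,4,4-trimethylcyclohex-1-ene, via tertiary alcohol 11 (not isolated)
Conditions: MeMgBr, Et2O, 0 °C; aq. NH4Cl; crude alcohol, TsOH (cat.), toluene, 80 °C
Reagents that add atoms: methylmagnesium bromide, C[Mg]Br
Why: Grignard addition followed by acid-catalysed E1 dehydration gives the Zaitsev endocyclic trisubstituted alkene.

Step 10
Reactants: 12 1,4,4-trimethylcyclohex-1-ene
Product: 13 (1S,6R)-3,3,6-trimethyl-7-oxabicyclo[4.1.0]heptane
Conditions: L-fructose-derived Shi ketone (30 mol %), Oxone, K2CO3, Bu4NHSO4 (cat.), MeCN–DMM–aq. buffer, 0 °C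
Reagents that add atoms: Oxone (potassium peroxymonosulfate), [K+].[O-]S(=O)(=O)OO
Why: Shi asymmetric epoxidation of the trisubstituted cycloalkene sets the tertiary C19–O stereocentre by catalyst control.

Step 11
Reactants: 13 (1S,6R)-epoxide
Product: 15 (R)-1,4,4-trimethylcyclohex-2-en-1-ol, via hydroxy selenide 14 (not isolated)
Conditions: PhSeSePh, NaBH4, EtOH, reflux; then 30% H2O2, THF, 0 °C to rt
Reagents that add atoms: none
Why: Epoxide-to-allylic-alcohol transposition: phenylselenolate opens the epoxide trans-diaxially at the secondary carbon, and selenoxide syn-elimination can only run away from the hydrogen-free carbinol carbon, so the tertiary C–O bond and its configuration are kept.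

Step 12
Reactants: 9 saturated C15 acid; 15 (R)-1,4,4-trimethylcyclohex-2-en-1-ol
Product: 17 (R)-1,4,4-trimethylcyclohex-2-en-1-yl ester of 9, via mixed anhydride 16 (not isolated)
Conditions: 2,4,6-trichlorobenzoyl chloride, Et3N, THF, rt; then 15 (excess), DMAP, toluene, 60 °C
Reagents that add atoms: none
Why: Yamaguchi esterification through the mixed anhydride and the acylpyridinium ion acylates the hindered tertiary allylic alcohol without touching a stereocentre.

Step 13
Reactants: 17 tertiary allylic ester
Product: 20 (14R,22S)-acid (new C14–C22 bond, ring D alkene now C18=C19), via silyl ketene acetal 18 (not isolated), via trimethylsilyl ester 19 (not isolated)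
Conditions: LDA, TMSCl, THF–DMPU, −78 °C, then 60 °C; dilute aq. acid work-up
Reagents that add atoms: none
Why: Ireland–Claisen [3,3]-rearrangement: the bond to C22 forms on the face that the C19 oxygen leaves, so the C19 configuration is transferred to C22, and the (Z)-silyl ketene acetal reacting through a boat (the chair is blocked by the axial C23 methyl) with its chain turned away from the ring sets C14.

Step 14
Reactants: 20 (14R,22S)-acid
Product: 21 methyl ketone (C15 ketone)
Conditions: MeLi (2.1 equiv), Et2O, 0 °C; poured into aq. NH4Cl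
Reagents that add atoms: methyllithium, [Li]C
Why: Addition of methyllithium to the lithium carboxylate stops at the stable gem-dialkoxide, which gives the ketone on hydrolysis without enolising C14.

Step 15
Reactants: 21 methyl ketone
Product: 22 tertiary vinyl carbinol (C15 epimers)
Conditions: vinylmagnesium bromide, THF, −78 to 0 °C
Reagents that add atoms: vinylmagnesium bromide, C=C[Mg]Br
Why: Grignard 1,2-addition supplies C16 and C17; the new C15 centre need not be controlled because it is ionised in step 16.

Step 16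
Reactants: 22 tertiary vinyl carbinol
Product: 23 Δ15(16) olefin triol (14R,18S,19S,22R; rings A–D complete)
Conditions: TsOH·H2O (0.3 equiv), THF–H2O 3:1, 0 °C to rt
Reagents that add atoms: water, O
Why: Terpineol-type cation–olefin cyclisation (closest analogy: linalool to α-terpineol): the allyl cation from C15 is attacked at C17 by C18 of the ring D alkene on the face that carries the tether (axial attack, hence cis C18/C22 fusion), water captures the tertiary C19 cation anti to the new C17–C18 bond (trans-diaxial addition, setting C19), and the same acid hydrolyses both TES ethers.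

Step 17
Reactants: 23 Δ15(16) olefin triol
Product: 24 target
Conditions: O2, hν (visible), tetraphenylporphyrin (cat.), CH2Cl2–MeOH, −20 °C
Reagents that add atoms: oxygen, O=O
Why: Schenck ene reaction: singlet oxygen bonds to C16 while abstracting the allylic H-14 from the same (α) face, which moves the alkene to C14=C15 and fixes C16 as R from the C14 configuration; regioisomeric hydroperoxides from abstraction at C17 or the C15 methyl are the expected by-products.

## Compound list

1 | (2E,6E)-farnesol | OC/C=C(\C)CC/C=C(\C)CCC=C(C)C | starting material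
2 | tert-butyl (2E,6E)-farnesyl carbonate | CC(C)(C)OC(=O)OC/C=C(\C)CC/C=C(\C)CCC=C(C)C | intermediate
3 | (3S,6S,7S)-bis-epoxide of 2 (C2–C3 and C6–C7 epoxides, 10E alkene) | CC(C)(C)OC(=O)OC/C=C(\C)CC[C@@H]1O[C@@]1(C)CC[C@@H]1OC1(C)C | intermediate
4 | tricyclic carbonate: trans-fused oxepane/cyclohexane, C10–O/C12–O cyclic carbonate, C3–OTMS | O=C1OC[C@H]2[C@]3(C)CC[C@H](O[Si](C)(C)C)C(C)(C)O[C@H]3CC[C@]2(C)O1 | intermediate
5 | A/B triol (C3–OH, C10–OH, C12–OH; ring configurations as in 24) | OC[C@H]1[C@]2(C)CC[C@H](O)C(C)(C)O[C@H]2CC[C@]1(C)O | intermediate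
6 | tris(triethylsilyl) ether of 5 | CC[Si](CC)(CC)OC[C@H]1[C@]2(C)CC[C@H](O[Si](CC)(CC)CC)C(C)(C)O[C@H]2CC[C@]1(C)O[Si](CC)(CC)CC | intermediate
7 | C12 aldehyde, C3,C10-bis-OTES | O=C[C@H]1[C@]2(C)CC[C@H](O[Si](CC)(CC)CC)C(C)(C)O[C@H]2CC[C@]1(C)O[Si](CC)(CC)CC | intermediate
8 | (12Z)-alkenoic acid (C15 CO2H), bis-OTES | OC(=O)C/C=C\[C@H]1[C@]2(C)CC[C@H](O[Si](CC)(CC)CC)C(C)(C)O[C@H]2CC[C@]1(C)O[Si](CC)(CC)CC | intermediate
9 | saturated C15 acid, bis-OTES | OC(=O)CCC[C@H]1[C@]2(C)CC[C@H](O[Si](CC)(CC)CC)C(C)(C)O[C@H]2CC[C@]1(C)O[Si](CC)(CC)CC | intermediate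
10 | 4,4-dimethylcyclohexanone | CC1(C)CCC(=O)CC1 | starting material
11 | 1,4,4-trimethylcyclohexan-1-ol | CC1(C)CCC(C)(O)CC1 | intermediate
12 | 1,4,4-trimethylcyclohex-1-ene | CC1=CCC(C)(C)CC1 | intermediate
13 | (1S,6R)-3,3,6-trimethyl-7-oxabicyclo[4.1.0]heptane | CC1(C)CC[C@@]2(C)O[C@H]2C1 | intermediate
14 | (1R,2R)-1,4,4-trimethyl-2-(phenylselanyl)cyclohexan-1-ol | CC1(C)CC[C@@](C)(O)[C@H]([Se]c2ccccc2)C1 | intermediate
15 | (R)-1,4,4-trimethylcyclohex-2-en-1-ol | C[C@]1(O)C=CC(C)(C)CC1 | intermediate
16 | mixed anhydride of 9 with 2,4,6-trichlorobenzoic acid | O=C(CCC[C@H]1[C@]2(C)CC[C@H](O[Si](CC)(CC)CC)C(C)(C)O[C@H]2CC[C@]1(C)O[Si](CC)(CC)CC)OC(=O)c1c(Cl)cc(Cl)cc1Cl | intermediate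
17 | (R)-1,4,4-trimethylcyclohex-2-en-1-yl ester of 9 | C[C@]1(OC(=O)CCC[C@H]2[C@]3(C)CC[C@H](O[Si](CC)(CC)CC)C(C)(C)O[C@H]3CC[C@]2(C)O[Si](CC)(CC)CC)C=CC(C)(C)CC1 | intermediate
18 | (Z)-O-trimethylsilyl ketene acetal of 17 (chain cis to OSiMe3) | C[C@]1(O/C(O[Si](C)(C)C)=C/CC[C@H]2[C@]3(C)CC[C@H](O[Si](CC)(CC)CC)C(C)(C)O[C@H]3CC[C@]2(C)O[Si](CC)(CC)CC)C=CC(C)(C)CC1 | intermediate
19 | trimethylsilyl ester of 20 | C[Si](C)(C)OC(=O)[C@H](CC[C@H]1[C@]2(C)CC[C@H](O[Si](CC)(CC)CC)C(C)(C)O[C@H]2CC[C@]1(C)O[Si](CC)(CC)CC)[C@@H]1C=C(C)CCC1(C)C | intermediate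
20 | (14R,22S)-acid: C15 CO2H, C14–C22 bond, ring D Δ18(19) | OC(=O)[C@H](CC[C@H]1[C@]2(C)CC[C@H](O[Si](CC)(CC)CC)C(C)(C)O[C@H]2CC[C@]1(C)O[Si](CC)(CC)CC)[C@@H]1C=C(C)CCC1(C)C | intermediate
21 | methyl ketone (C15 ketone) | CC(=O)[C@H](CC[C@H]1[C@]2(C)CC[C@H](O[Si](CC)(CC)CC)C(C)(C)O[C@H]2CC[C@]1(C)O[Si](CC)(CC)CC)[C@@H]1C=C(C)CCC1(C)C | intermediate
22 | tertiary vinyl carbinol (C15 epimers) | C=CC(C)(O)[C@H](CC[C@H]1[C@]2(C)CC[C@H](O[Si](CC)(CC)CC)C(C)(C)O[C@H]2CC[C@]1(C)O[Si](CC)(CC)CC)[C@@H]1C=C(C)CCC1(C)C | intermediate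
23 | Δ15(16) olefin triol (3S,6S,7S,10S,11S,14R,18S,19S,22R) | CC1=CC[C@@H]2[C@@](C)(O)CCC(C)(C)[C@@H]2[C@H]1CC[C@H]1[C@]2(C)CC[C@H](O)C(C)(C)O[C@H]2CC[C@]1(C)O | intermediate
24 | target (3S,6S,7S,10S,11S,16R,18S,19S,22R) | CC1=C(CC[C@H]2[C@]3(C)CC[C@H](O)C(C)(C)O[C@H]3CC[C@]2(C)O)[C@@H]2[C@H](C[C@H]1OO)[C@@](C)(O)CCC2(C)C | target

## Step count and risks

Total steps: 17. Longest linear sequence: 14 steps (steps 1–8 and 12–17, from farnesol).

**Step 3 (key step).** The allylic-carbonate alkene is a weak π-nucleophile. The bicyclic epoxonium ion may therefore collapse by elimination or hydride shift before the C6–C11 bond forms, or the C10 cation may lose a proton faster than the Boc carbonyl captures it. The fallback sets out from 3 and comes back at 5. The carbonate of 3 would be removed with K2CO3 in methanol to give the diepoxy farnesol F1, which would be silylated (TBSCl, imidazole) to the TBS ether F2. The C10=C11 alkene then regains its nucleophilicity after the chemoselective epoxidation has already been done. The same TMSOTf cascade would now be ended by proton loss and give the exocyclic C10 methylene compound F3 together with its Δ9(10) isomer. A Mukaiyama hydration (Mn(dpm)3, PhSiH3, O2) would take both isomers through the same C10 radical, which is oxygenated from the equatorial side, to the tertiary alcohol F4. TBAF would then remove both silyl groups to give 5.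

**Step 17.** Singlet oxygen may abstract hydrogen from the C17 methylene or the C15 methyl group instead of the hindered tertiary C14–H, or attack the β face. In simple 1-methylcyclohexenes the mode needed here is the minor one, so the target could be a minor regioisomer. The fallback sets out from 23 and comes back at 24, and puts the oxygen on C16 by chemistry whose regioselectivity does not depend on the cis effect. A nitrosoarene ene reaction with 4-nitronitrosobenzene, which abstracts the twix hydrogen (H-14) selectively, would give the N-aryl hydroxylamine F5. Oxidation (MnO2) to the nitrone F6 and mild aqueous acid hydrolysis would give the enone F7. CBS reduction with the (R)-oxazaborolidine would give the (16S)-allylic alcohol F8 under reagent control. Mesylation at low temperature would give F9, which is allylic and is formed in preference to the neopentyl C3 and the tertiary alcohols, and displacement with anhydrous hydrogen peroxide with inversion would give 24.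

**Step 16.** The allyl cation may be lost to dienes by proton elimination or trapped by water before ring closure, and the C19 cation may eliminate or be attacked from the wrong face. The acid may also close an ether between the C19 hydroxyl and C15. The fallback sets out from 21 and comes back at 23, and replaces the cationic closure by epoxide opening and metathesis. mCPBA would epoxidise the C18=C19 alkene of 21 on the face opposite to the C14 substituent to give the epoxy ketone F10. Wittig methylenation (Ph3P=CH2) would give the isopropenyl epoxide F11. An allyl cuprate (allylMgBr, CuI) would open the epoxide trans-diaxially at C18 to give the allyl carbinol F12, which already has the C19 alcohol and the cis C18/C22 relationship of the target. Ring-closing metathesis (Grubbs II catalyst) would form the C15=C16 alkene in the bis-silyl ether F13, and TBAF would give 23.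

## Further compounds

F1 | step 3 | (2E,6S,7S,10S)-6,7:10,11-diepoxyfarnesol | OC/C=C(\C)CC[C@@H]1O[C@@]1(C)CC[C@@H]1OC1(C)C
F2 | step 3 | tert-butyldimethylsilyl ether of F1 | CC(C)(C)[Si](C)(C)OC/C=C(\C)CC[C@@H]1O[C@@]1(C)CC[C@@H]1OC1(C)C
F3 | step 3 | A/B bicycle with exocyclic C10 methylene, C3–OTMS, C12–OTBS | CC(C)(C)[Si](C)(C)OC[C@H]1[C@]2(C)CC[C@H](O[Si](C)(C)C)C(C)(C)O[C@H]2CCC1=C
F4 | step 3 | C10 tertiary alcohol, C3–OTMS, C12–OTBS | CC(C)(C)[Si](C)(C)OC[C@H]1[C@]2(C)CC[C@H](O[Si](C)(C)C)C(C)(C)O[C@H]2CC[C@]1(C)O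
F5 | step 17 | C16 N-hydroxy-N-(4-nitrophenyl)amine with C14=C15 alkene | CC1=C(CC[C@H]2[C@]3(C)CC[C@H](O)C(C)(C)O[C@H]3CC[C@]2(C)O)[C@@H]2[C@H](C[C@H]1N(O)c1ccc(cc1)[N+]([O-])=O)[C@@](C)(O)CCC2(C)C
F6 | step 17 | C16 N-(4-nitrophenyl)nitrone | CC1=C(CC[C@H]2[C@]3(C)CC[C@H](O)C(C)(C)O[C@H]3CC[C@]2(C)O)[C@@H]2[C@H](CC1=[N+]([O-])c1ccc(cc1)[N+]([O-])=O)[C@@](C)(O)CCC2(C)C
F7 | step 17 | C16 enone (C14=C15–C16=O) | CC1=C(CC[C@H]2[C@]3(C)CC[C@H](O)C(C)(C)O[C@H]3CC[C@]2(C)O)[C@@H]2[C@H](CC1=O)[C@@](C)(O)CCC2(C)C
F8 | step 17 | (16S)-allylic alcohol | CC1=C(CC[C@H]2[C@]3(C)CC[C@H](O)C(C)(C)O[C@H]3CC[C@]2(C)O)[C@@H]2[C@H](C[C@@H]1O)[C@@](C)(O)CCC2(C)C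
F9 | step 17 | (16S)-allylic methanesulfonate | CC1=C(CC[C@H]2[C@]3(C)CC[C@H](O)C(C)(C)O[C@H]3CC[C@]2(C)O)[C@@H]2[C@H](C[C@@H]1OS(C)(=O)=O)[C@@](C)(O)CCC2(C)C
F10 | step 16 | C18–C19 epoxide of methyl ketone 21 | CC(=O)[C@H](CC[C@H]1[C@]2(C)CC[C@H](O[Si](CC)(CC)CC)C(C)(C)O[C@H]2CC[C@]1(C)O[Si](CC)(CC)CC)[C@@H]1[C@H]2O[C@@]2(C)CCC1(C)C
F11 | step 16 | isopropenyl epoxide (C15 methylene) | C=C(C)[C@H](CC[C@H]1[C@]2(C)CC[C@H](O[Si](CC)(CC)CC)C(C)(C)O[C@H]2CC[C@]1(C)O[Si](CC)(CC)CC)[C@@H]1[C@H]2O[C@@]2(C)CCC1(C)C
F12 | step 16 | C18-allyl C19-carbinol diene | C=C(C)[C@H](CC[C@H]1[C@]2(C)CC[C@H](O[Si](CC)(CC)CC)C(C)(C)O[C@H]2CC[C@]1(C)O[Si](CC)(CC)CC)[C@@H]1[C@H](CC=C)[C@@](C)(O)CCC1(C)C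
F13 | step 16 | C3,C10-bis(triethylsilyl) ether of 23 | CC1=CC[C@@H]2[C@@](C)(O)CCC(C)(C)[C@@H]2[C@H]1CC[C@H]1[C@]2(C)CC[C@H](O[Si](CC)(CC)CC)C(C)(C)O[C@H]2CC[C@]1(C)O[Si](CC)(CC)CC
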